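At early times the dawn run at −5 °C climbs to 1.9 % of left-handed product by 40.0 min, an early slope of 4.75 × 10⁻⁴ min⁻¹, the left-handed product made per minute as a fraction of both substrates charged; as a reading it carries the scatter of 1 percentage point.

| setting | winter | dawn | summer | Thursday's | Saturday's | Sunday's |
|---|---|---|---|---|---|---|
| left-handed substrate | 0.17 M | 0.38 M | 0.25 M | 0.25 M | 0.25 M | 0.25 M |
| right-handed substrate | 0.17 M | 0.38 M | 0.25 M | 0.25 M | 0.25 M | 0.25 M |
| reagent | 0.275 M | 0.275 M | 0.275 M | 0.275 M | 0.275 M | 0.275 M |
| precatalyst | 14 mM | 14 mM | 21 mM | 14 mM | 14 mM | 14 mM |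
| temperature | −40 °C | −5 °C | −40 °C | 25 °C | −35 °C | −5 °C |
| remark | run made earlier | run made earlier | run made earlier |  |  |  |
| time |  |  |  | 40 min | 40 min | 40 min |

| winter: time / min | winter: left-handed product / % | dawn: time / min | dawn: left-handed product / % | summer: time / min | summer: left-handed product / % |
|---|---|---|---|---|---|
| 90.0 | 1.2 | 20.0 | 1.0 | 240 | 0.2 |
| 300 | 0 | 40.0 | 1.9 | 480 | 0 |
| 480 | 1.6 | 60.0 | 2.1 | 720 | 1.5 |
| 720 | 0 | 120 | 4.6 | 900 | 0 |
| 1200 | 1.2 | 240 | 11.9 | 1200 | 1.4 |

(scatter of a reading: 1 percentage point)

* the best flask by amount of left-handed product, in percent of the left-handed substrate and right-handed substrate together charged; "all alike" if 1.5 percentage points covers them all (Thursday's / Saturday's / Sunday's / all alike)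
* amount of left-handed product at the end, in percent of the left-handed substrate and right-handed substrate together charged, Thursday's
* amount of left-handed product at the end, in percent of the left-handed substrate and right-handed substrate together charged, Saturday's
* amount of left-handed product at the end, in percent of the left-handed substrate and right-handed substrate together charged, Sunday's

- free catalyst is single-handed; left-handed substrate and right-handed substrate are mirror images of each other, charged as a racemate, each of them at the stated concentration

Does Sunday's follow the dawn run? Sunday's shares its temperature, reagent and precatalyst, so if the percentage slope holds across the substrate charges, Sunday's reaches 1.90 % in 40 min.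

What does cold take away? The winter run reads 1.2 % at 1200 min, a reading close to the scatter that gives a slope of 1.00 × 10⁻⁵ min⁻¹, so by these readings the dawn run is 47.5 times steeper. Saturday's, close to that cold, is then reckoned at about 0.0400 %, less than the scatter.

What does warmth add? Taken once more for the step up to Thursday's 25 °C, a factor of that size asks for 90.2 %, more than the 50.0 % charged as left-handed substrate. The straight slope therefore overruns Thursday's charge and is no estimate of its amount, yet this reckoning still ranks Thursday's first.

The forecast gives 22 % for Thursday's, 0.1 % for Saturday's and 2.5 % for Sunday's, higher on Sunday's than this reckoning, and names Thursday's as best. Of Thursday's it warns: “This is a long extrapolation”.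

The flasks give 25.4 % for Thursday's, 0 % for Saturday's and 1.53 % for Sunday's, so Thursday's is best; the early slope's 1.90 % for Sunday's stands 0.37 points above the result, less than the scatter.

    free catalyst + left-handed substrate ⇌ catalyst intermediate A (K = 31.0 M⁻¹, k = 840 M⁻¹ min⁻¹, Ea = 50.0 kJ mol⁻¹, ΔH = −34.0 kJ mol⁻¹)
    free catalyst + right-handed substrate ⇌ catalyst intermediate B (K = 50.0 M⁻¹, k = 150 M⁻¹ min⁻¹, Ea = 46.0 kJ mol⁻¹, ΔH = −53.0 kJ mol⁻¹)
    reagent + catalyst intermediate A → free catalyst + left-handed product (k = 13.0 M⁻¹ min⁻¹, Ea = 51.0 kJ mol⁻¹)
    reagent + catalyst intermediate B → free catalyst + right-handed product (k = 2.80 M⁻¹ min⁻¹, Ea = 57.0 kJ mol⁻¹)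
    left-handed product ⇌ right-handed product (k = 0.880 min⁻¹, Ea = 76.0 kJ mol⁻¹)
    precatalyst → free catalyst (k = 0.200 min⁻¹, Ea = 75.0 kJ mol⁻¹)
    (constants at 25 °C)

In Sunday's at 40.0 min, binding of free catalyst to left-handed substrate relaxes with a half-life of 1.92 s, while the reagent's half-life by its step with catalyst intermediate A is 7.7 h. At 40.0 min Sunday's holds 0.378 % of its catalyst free, 8.19 % as catalyst intermediate A, 15.2 % as catalyst intermediate B and 76.3 % as precatalyst.

The neighbour flask, Sunday's with 1.1 M of reagent, is reckoned as a pseudo-first-order case: the early slope scaled by the reagent gives 7.60 % of left-handed product in 40 min. That neighbour flask gives 6.09 %.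

The runs are simulated from invented constants; scatter was added.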